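The isoflavone is cut at O1–C8a and C4–C4a, bonds to two adjacent carbons of ring A. That adjacency is the feature exploited: one ring A benzyne takes up the oxygen and the acyl carbon of a ring B arylacetic acid in a single operation, giving the 2-hydroxydeoxybenzoin without closing a ring, while the C5 alkoxy group beside the triple bond decides which end receives oxygen and thereby fixes the prenyl group at C6. The aryne precursor is a 2-(trimethylsilyl)aryl triflate carrying two MOM ethers and the prenyl group; its partner is a MOM-protected acid with a free tertiary alcohol.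

Key step: step 12

Assumption (chemistry): the tertiary alcohol of the ring B acid is carried unprotected, because a neutral, hindered hydroxyl traps arynes far more slowly than a carboxylate and any fluoride-stable protecting group for it would demand a harsher final deprotection; phloroglucinol is used anhydrous; the target has no stereocentre.

Step 1
Reactants: 1 phloroglucinol (benzene-1,3,5-triol)
Product: 2 5-{[tri(propan-2-yl)silyl]oxy}benzene-1,3-diol
Conditions: 1 (3 equiv), TIPSCl (1 equiv), imidazole (1.5 equiv), DMF, 0 °C to rt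
Reagents that add atoms: chlorotri(propan-2-yl)silane (TIPSCl), CC(C)[Si](Cl)(C(C)C)C(C)C
Why: Phenol O-silylation with a silyl chloride and imidazole, run with the cheap symmetric triol in excess so that statistics favour the mono-ether, the surplus triol being removed by aqueous extraction.

Step 2
Reactants: 2 5-{[tri(propan-2-yl)silyl]oxy}benzene-1,3-diol
Product: 3 [3,5-bis(methoxymethoxy)phenoxy]tri(propan-2-yl)silane
Conditions: MOMCl (2.5 equiv), i-Pr2NEt (3 equiv), CH2Cl2, 0 °C to rt
Reagents that add atoms: chloromethyl methyl ether (MOMCl), COCCl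
Why: Williamson-type O-alkylation of both free phenols under amine conditions that leave the hindered aryl silyl ether in place.

Step 3
Reactants: 3 [3,5-bis(methoxymethoxy)phenoxy]tri(propan-2-yl)silane; 4 prenyl bromide (1-bromo-3-methylbut-2-ene)
Product: 7 [3,5-bis(methoxymethoxy)-4-(3-methylbut-2-en-1-yl)phenoxy]tri(propan-2-yl)silane, via aryllithium 5 (not isolated), via arylcopper 6 (not isolated)
Conditions: n-BuLi (1.1 equiv), THF, 0 °C; CuI (1.0 equiv), −40 °C; 4 (1.3 equiv), −78 °C to rt
Reagents that add atoms: none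
Why: Directed ortho-metalation should occur at the one ring position flanked by both MOM ethers (the bulky silyloxy group shields the other two), and the derived arylcopper is alkylated at the primary carbon of the allylic bromide (SN2 allylation) to give the linear prenyl group.

Step 4
Reactants: 7 [3,5-bis(methoxymethoxy)-4-(3-methylbut-2-en-1-yl)phenoxy]tri(propan-2-yl)silane
Product: 8 3,5-bis(methoxymethoxy)-4-(3-methylbut-2-en-1-yl)phenol
Conditions: TBAF (1.1 equiv), THF, 0 °C
Reagents that add atoms: none
Why: Fluoride-induced desilylation of the aryl silyl ether, driven by Si–F bond formation, leaves acetals and alkene untouched and unveils a phenol whose two open ring positions are equivalent by symmetry.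

Step 5
Reactants: 8 3,5-bis(methoxymethoxy)-4-(3-methylbut-2-en-1-yl)phenol
Product: 9 2-bromo-3,5-bis(methoxymethoxy)-4-(3-methylbut-2-en-1-yl)phenol
Conditions: NBS (1.0 equiv), CH2Cl2, −78 °C
Reagents that add atoms: N-bromosuccinimide (NBS), O=C1CCC(=O)N1Br
Why: Electrophilic aromatic bromination ortho to the free hydroxyl of a triply oxygen-activated ring should be much faster at low temperature than attack on the trisubstituted alkene, and symmetry makes the site of monobromination unambiguous.

Step 6
Reactants: 9 2-bromo-3,5-bis(methoxymethoxy)-4-(3-methylbut-2-en-1-yl)phenol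
Product: 12 3,5-bis(methoxymethoxy)-4-(3-methylbut-2-en-1-yl)-2-(trimethylsilyl)phenyl trifluoromethanesulfonate, via trimethylsilyl ether 10 (not isolated), via lithium silylphenoxide 11 (not isolated)
Conditions: HMDS, THF, 65 °C, then evaporation; n-BuLi (1.1 equiv), THF, −100 to −78 °C; Tf2O (1.2 equiv), −78 °C
Reagents that add atoms: hexamethyldisilazane (HMDS), C[Si](C)(C)N[Si](C)(C)C; trifluoromethanesulfonic anhydride (Tf2O), O=S(=O)(OS(=O)(=O)C(F)(F)F)C(F)(F)F
Why: O-silylation, bromine–lithium exchange and an anionic 1,3 O-to-C silyl shift (retro-Brook rearrangement) place the trimethylsilyl group on carbon, and the lithium phenoxide so released is trapped as the triflate, the standard entry to 2-silylaryl triflates.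

Step 7
Reactants: 13 3,4-dihydrocoumarin (chroman-2-one)
Product: 14 2-(3-hydroxy-3-methylbutyl)phenol
Conditions: MeMgBr (3 equiv), THF, 0 °C to rt; aq. NH4Cl
Reagents that add atoms: methylmagnesium bromide, C[Mg]Br
Why: Double Grignard addition to the lactone carbonyl opens the ring and builds the tertiary alcohol in one operation.

Step 8
Reactants: 14 2-(3-hydroxy-3-methylbutyl)phenol
Product: 15 4-bromo-2-(3-hydroxy-3-methylbutyl)phenol
Conditions: NBS (1.0 equiv), MeCN, 0 °C
Reagents that add atoms: N-bromosuccinimide (NBS), O=C1CCC(=O)N1Br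
Why: Electrophilic aromatic bromination of a phenol in acetonitrile is para-selective, one ortho position being blocked by the side chain and the other being the minor site.

Step 9
Reactants: 15 4-bromo-2-(3-hydroxy-3-methylbutyl)phenol
Product: 16 4-[5-bromo-2-(methoxymethoxy)phenyl]-2-methylbutan-2-ol
Conditions: MOMCl (1.2 equiv), i-Pr2NEt (1.5 equiv), CH2Cl2, 0 °C
Reagents that add atoms: chloromethyl methyl ether (MOMCl), COCCl
Why: Chemoselective Williamson-type O-alkylation of the acidic phenol, which the amine base activates, while the hindered tertiary alcohol does not react at this temperature.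

Step 10
Reactants: 16 4-[5-bromo-2-(methoxymethoxy)phenyl]-2-methylbutan-2-ol
Product: 17 ethyl [3-(3-hydroxy-3-methylbutyl)-4-(methoxymethoxy)phenyl]acetate
Conditions: BrZnCH2CO2Et (2.5 equiv, THF solution), Pd2(dba)3 (1 mol %), XPhos (4 mol %), THF, 60 °C
Reagents that add atoms: (2-ethoxy-2-oxoethyl)zinc bromide, CCOC(=O)C[Zn]Br
Why: Palladium-catalysed Negishi-type coupling of a Reformatsky reagent with the aryl bromide (ester α-arylation) installs the acetate unit under conditions mild enough for the acetal, the excess zinc reagent covering any that the free hydroxyl consumes.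

Step 11
Reactants: 17 ethyl [3-(3-hydroxy-3-methylbutyl)-4-(methoxymethoxy)phenyl]acetate
Product: 18 [3-(3-hydroxy-3-methylbutyl)-4-(methoxymethoxy)phenyl]acetic acid
Conditions: LiOH·H2O (3 equiv), THF/MeOH/H2O, rt; then 1 M HCl to pH 4, 0 °C
Reagents that add atoms: lithium hydroxide, [Li+].[OH-]
Why: Ester saponification followed by brief cold acidification to pH 4, which liberates the acid without hydrolysing the aryl MOM ether.

Step 12
Reactants: 12 3,5-bis(methoxymethoxy)-4-(3-methylbut-2-en-1-yl)-2-(trimethylsilyl)phenyl trifluoromethanesulfonate; 18 [3-(3-hydroxy-3-methylbutyl)-4-(methoxymethoxy)phenyl]acetic acid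
Product: 20 1-[2-hydroxy-4,6-bis(methoxymethoxy)-5-(3-methylbut-2-en-1-yl)phenyl]-2-[3-(3-hydroxy-3-methylbutyl)-4-(methoxymethoxy)phenyl]ethan-1-one, via benzyne 19 (not isolated)
Conditions: 12 (1.0 equiv), 18 (1.3 equiv), CsF (4 equiv), THF, 125 °C, sealed tube; aq. NH4Cl
Reagents that add atoms: none
Why: Fluoride attacks silicon and expels triflate to give benzyne 19; the cesium carboxylate of 18 adds through oxygen to C8a, and the aryl anion formed at C4a attacks the neighbouring ester carbonyl in a four-centre 1,3 O-to-C acyl shift that ends as the phenoxide of the ortho-hydroxy ketone. The closest known reaction type is the fluoride-mediated insertion of arynes into the C–O bond of carboxylic acids, an O-arylation followed by an anionic Fries-type acyl migration, established for simple acids in hot THF. No ring is closed and no stereocentre is formed; only the C8a–O1 and C4a–C4 bonds are made. Regioselectivity is required and is secured by the C5 methoxymethoxy group next to the triple bond, whose inductive effect stabilises negative charge at C4a and so sends the nucleophile to the distal, unhindered C8a, leaving the only free ring A oxygen para to the prenyl group. Chemoselectivity between the two oxygen nucleophiles of 18 rests on the anionic carboxylate being far more nucleophilic than the neutral, hindered tertiary hydroxyl, and the acid is taken in slight excess so that carboxylate also outcompetes the product phenoxide for the aryne. The hot aprotic medium should favour the intramolecular acyl shift over protonation of the aryl anion, which would stop at the aryl ester.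

Step 13
Reactants: 20 1-[2-hydroxy-4,6-bis(methoxymethoxy)-5-(3-methylbut-2-en-1-yl)phenyl]-2-[3-(3-hydroxy-3-methylbutyl)-4-(methoxymethoxy)phenyl]ethan-1-one
Product: 22 3-[3-(3-hydroxy-3-methylbutyl)-4-(methoxymethoxy)phenyl]-5,7-bis(methoxymethoxy)-6-(3-methylbut-2-en-1-yl)-4H-chromen-4-one, via enaminone 21 (not isolated)
Conditions: Me2NCH(OMe)2 (3 equiv), toluene, 90 °C
Reagents that add atoms: N,N-dimethylformamide dimethyl acetal, COC(OC)N(C)C
Why: Condensation of the formamide acetal with the doubly activated methylene gives the enaminone, and the ortho phenol then closes ring C by 6-endo-trig conjugate addition and loss of dimethylamine, the standard deoxybenzoin-to-isoflavone annulation.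

Step 14
Reactants: 22 3-[3-(3-hydroxy-3-methylbutyl)-4-(methoxymethoxy)phenyl]-5,7-bis(methoxymethoxy)-6-(3-methylbut-2-en-1-yl)-4H-chromen-4-one
Product: 23 Coloratanin A, 5,7-dihydroxy-3-[4-hydroxy-3-(3-hydroxy-3-methylbutyl)phenyl]-6-(3-methylbut-2-en-1-yl)-4H-chromen-4-one
Conditions: HCl (1.25 M in MeOH), MeOH, 0 °C to rt
Reagents that add atoms: none
Why: Acid-catalysed methanolysis (acetal exchange) of the three aryl methoxymethyl ethers should proceed under conditions too mild to ionise the tertiary alcohol or to cyclise the prenyl group onto a neighbouring phenol.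

Compound list
1 | phloroglucinol (benzene-1,3,5-triol) | Oc1cc(O)cc(O)c1 | starting material
2 | 5-{[tri(propan-2-yl)silyl]oxy}benzene-1,3-diol | CC(C)[Si](Oc1cc(O)cc(O)c1)(C(C)C)C(C)C | intermediate
3 | [3,5-bis(methoxymethoxy)phenoxy]tri(propan-2-yl)silane | COCOc1cc(OCOC)cc(O[Si](C(C)C)(C(C)C)C(C)C)c1 | intermediate
4 | prenyl bromide (1-bromo-3-methylbut-2-ene) | CC(C)=CCBr | starting material
5 | {2,6-bis(methoxymethoxy)-4-[tri(propan-2-yl)silyloxy]phenyl}lithium | [Li]c1c(OCOC)cc(O[Si](C(C)C)(C(C)C)C(C)C)cc1OCOC | intermediate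
6 | {2,6-bis(methoxymethoxy)-4-[tri(propan-2-yl)silyloxy]phenyl}copper | [Cu]c1c(OCOC)cc(O[Si](C(C)C)(C(C)C)C(C)C)cc1OCOC | intermediate
7 | [3,5-bis(methoxymethoxy)-4-(3-methylbut-2-en-1-yl)phenoxy]tri(propan-2-yl)silane | COCOc1cc(O[Si](C(C)C)(C(C)C)C(C)C)cc(OCOC)c1CC=C(C)C | intermediate
8 | 3,5-bis(methoxymethoxy)-4-(3-methylbut-2-en-1-yl)phenol | COCOc1cc(O)cc(OCOC)c1CC=C(C)C | intermediate
9 | 2-bromo-3,5-bis(methoxymethoxy)-4-(3-methylbut-2-en-1-yl)phenol | COCOc1cc(O)c(Br)c(OCOC)c1CC=C(C)C | intermediate
10 | [2-bromo-3,5-bis(methoxymethoxy)-4-(3-methylbut-2-en-1-yl)phenoxy]trimethylsilane | COCOc1cc(O[Si](C)(C)C)c(Br)c(OCOC)c1CC=C(C)C | intermediate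
11 | lithium 3,5-bis(methoxymethoxy)-4-(3-methylbut-2-en-1-yl)-2-(trimethylsilyl)phenoxide | [Li]Oc1cc(OCOC)c(CC=C(C)C)c(OCOC)c1[Si](C)(C)C | intermediate
12 | 3,5-bis(methoxymethoxy)-4-(3-methylbut-2-en-1-yl)-2-(trimethylsilyl)phenyl trifluoromethanesulfonate | COCOc1cc(OS(=O)(=O)C(F)(F)F)c([Si](C)(C)C)c(OCOC)c1CC=C(C)C | intermediate
13 | 3,4-dihydrocoumarin (chroman-2-one) | O=C1CCc2ccccc2O1 | starting material
14 | 2-(3-hydroxy-3-methylbutyl)phenol | CC(C)(O)CCc1ccccc1O | intermediate
15 | 4-bromo-2-(3-hydroxy-3-methylbutyl)phenol | CC(C)(O)CCc1cc(Br)ccc1O | intermediate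
16 | 4-[5-bromo-2-(methoxymethoxy)phenyl]-2-methylbutan-2-ol | COCOc1ccc(Br)cc1CCC(C)(C)O | intermediate
17 | ethyl [3-(3-hydroxy-3-methylbutyl)-4-(methoxymethoxy)phenyl]acetate | CCOC(=O)Cc1ccc(OCOC)c(CCC(C)(C)O)c1 | intermediate
18 | [3-(3-hydroxy-3-methylbutyl)-4-(methoxymethoxy)phenyl]acetic acid | OC(=O)Cc1ccc(OCOC)c(CCC(C)(C)O)c1 | intermediate
19 | 3,5-bis(methoxymethoxy)-4-(3-methylbut-2-en-1-yl)benzyne (1,2-didehydrobenzene, triple bond between the former triflate and silyl carbons) | COCOC1=CC#CC(OCOC)=C1CC=C(C)C | intermediate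
20 | 1-[2-hydroxy-4,6-bis(methoxymethoxy)-5-(3-methylbut-2-en-1-yl)phenyl]-2-[3-(3-hydroxy-3-methylbutyl)-4-(methoxymethoxy)phenyl]ethan-1-one | COCOc1cc(O)c(C(=O)Cc2ccc(OCOC)c(CCC(C)(C)O)c2)c(OCOC)c1CC=C(C)C | intermediate
21 | 3-(dimethylamino)-1-[2-hydroxy-4,6-bis(methoxymethoxy)-5-(3-methylbut-2-en-1-yl)phenyl]-2-[3-(3-hydroxy-3-methylbutyl)-4-(methoxymethoxy)phenyl]prop-2-en-1-one (alkene geometry not defined) | COCOc1cc(O)c(C(=O)C(=CN(C)C)c2ccc(OCOC)c(CCC(C)(C)O)c2)c(OCOC)c1CC=C(C)C | intermediate
22 | 3-[3-(3-hydroxy-3-methylbutyl)-4-(methoxymethoxy)phenyl]-5,7-bis(methoxymethoxy)-6-(3-methylbut-2-en-1-yl)-4H-chromen-4-one | COCOc1cc2occ(-c3ccc(OCOC)c(CCC(C)(C)O)c3)c(=O)c2c(OCOC)c1CC=C(C)C | intermediate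
23 | Coloratanin A, 5,7-dihydroxy-3-[4-hydroxy-3-(3-hydroxy-3-methylbutyl)phenyl]-6-(3-methylbut-2-en-1-yl)-4H-chromen-4-one | CC(C)=CCc1c(O)cc2occ(-c3ccc(O)c(CCC(C)(C)O)c3)c(=O)c2c1O | target

Total step count: 14.
Longest linear sequence: 9 steps (steps 1–6, then 12–14, from phloroglucinol). The ring B branch (steps 7–11) is 5 steps before the convergence.

Steps most likely to fail

Step 12. After O-arylation, the aryl anion may be quenched faster than it undergoes the four-centre acyl shift. The proton could come from the acidic benzylic methylene of the aryl ester or from the tertiary hydroxyl, and the reaction would then stop at the aryl ester. The hindered aryne may also be drained by the product phenoxide. The fallback makes the aryl–carbonyl bond by organometallic addition; it sets out from 9 and 17 and comes back at 20. Bromophenol 9 would be O-allylated (allyl bromide, K2CO3, DMF) to 1-(allyloxy)-2-bromo-3,5-bis(methoxymethoxy)-4-(3-methylbut-2-en-1-yl)benzene F1. Ester 17 would be reduced with i-Bu2AlH at −78 °C to 2-[3-(3-hydroxy-3-methylbutyl)-4-(methoxymethoxy)phenyl]acetaldehyde F2. Bromine–lithium exchange on F1 (n-BuLi, THF, −78 °C), transmetalation with anhydrous CeCl3 and addition of F2 should give the racemic carbinol 1-[2-(allyloxy)-4,6-bis(methoxymethoxy)-5-(3-methylbut-2-en-1-yl)phenyl]-2-[3-(3-hydroxy-3-methylbutyl)-4-(methoxymethoxy)phenyl]ethan-1-ol F3. The weakly basic organocerium reagent ArCeCl2 is taken in twofold excess to cover the free hydroxyl and should add to the enolisable aldehyde without deprotonating it. Dess–Martin oxidation would give the ketone 1-[2-(allyloxy)-4,6-bis(methoxymethoxy)-5-(3-methylbut-2-en-1-yl)phenyl]-2-[3-(3-hydroxy-3-methylbutyl)-4-(methoxymethoxy)phenyl]ethan-1-one F4. Deallylation with Pd(PPh3)4 and morpholine (Tsuji–Trost allyl transfer) would then deliver 20.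

Step 5. The brominating agent may add to the prenyl double bond or brominate the ring twice. The fallback replaces electrophilic halogenation by carbamate-directed ortho-silylation; it sets out from 8 and comes back at 12. Phenol 8 would be treated with isopropyl isocyanate and catalytic Et3N to give 3,5-bis(methoxymethoxy)-4-(3-methylbut-2-en-1-yl)phenyl N-(propan-2-yl)carbamate F5. In situ N-silylation (TBSOTf, TMEDA), directed ortho-lithiation (n-BuLi, TMEDA, Et2O, −78 °C) and a TMSCl quench should give, after work-up, 3,5-bis(methoxymethoxy)-4-(3-methylbut-2-en-1-yl)-2-(trimethylsilyl)phenyl N-(propan-2-yl)carbamate F6. DBU and Et2NH in MeCN at 40 °C would cleave the carbamate, and PhNTf2 added to the same flask would triflate the phenoxide to give 12.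

Step 14. Protic acid may promote hydroalkoxylation of the prenyl alkene by the C5 or C7 hydroxyl, or ionisation of the tertiary alcohol with capture by the C4' hydroxyl; either process forms a dimethylchroman ring. The fallback removes the acetals without protic acid by trans-protection to silyl ethers; it sets out from 22 and comes back at 23. TMSOTf and 2,2'-bipyridyl in CH2Cl2 at 0 °C should convert the aryl MOM ethers into aryl silyl ethers and silylate the tertiary hydroxyl as well. This would give 3-{3-[3-methyl-3-(trimethylsilyloxy)butyl]-4-(trimethylsilyloxy)phenyl}-6-(3-methylbut-2-en-1-yl)-5,7-bis(trimethylsilyloxy)-4H-chromen-4-one F7. K2CO3 in MeOH at rt would then remove all four silyl groups to give 23.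

Further compounds
F1 | step 12 | 1-(allyloxy)-2-bromo-3,5-bis(methoxymethoxy)-4-(3-methylbut-2-en-1-yl)benzene | C=CCOc1cc(OCOC)c(CC=C(C)C)c(OCOC)c1Br
F2 | step 12 | 2-[3-(3-hydroxy-3-methylbutyl)-4-(methoxymethoxy)phenyl]acetaldehyde | O=CCc1ccc(OCOC)c(CCC(C)(C)O)c1
F3 | step 12 | 1-[2-(allyloxy)-4,6-bis(methoxymethoxy)-5-(3-methylbut-2-en-1-yl)phenyl]-2-[3-(3-hydroxy-3-methylbutyl)-4-(methoxymethoxy)phenyl]ethan-1-ol (racemic) | C=CCOc1cc(OCOC)c(CC=C(C)C)c(OCOC)c1C(O)Cc1ccc(OCOC)c(CCC(C)(C)O)c1
F4 | step 12 | 1-[2-(allyloxy)-4,6-bis(methoxymethoxy)-5-(3-methylbut-2-en-1-yl)phenyl]-2-[3-(3-hydroxy-3-methylbutyl)-4-(methoxymethoxy)phenyl]ethan-1-one | C=CCOc1cc(OCOC)c(CC=C(C)C)c(OCOC)c1C(=O)Cc1ccc(OCOC)c(CCC(C)(C)O)c1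
F5 | step 5 | 3,5-bis(methoxymethoxy)-4-(3-methylbut-2-en-1-yl)phenyl N-(propan-2-yl)carbamate | CC(C)NC(=O)Oc1cc(OCOC)c(CC=C(C)C)c(OCOC)c1
F6 | step 5 | 3,5-bis(methoxymethoxy)-4-(3-methylbut-2-en-1-yl)-2-(trimethylsilyl)phenyl N-(propan-2-yl)carbamate | CC(C)NC(=O)Oc1cc(OCOC)c(CC=C(C)C)c(OCOC)c1[Si](C)(C)C
F7 | step 14 | 3-{3-[3-methyl-3-(trimethylsilyloxy)butyl]-4-(trimethylsilyloxy)phenyl}-6-(3-methylbut-2-en-1-yl)-5,7-bis(trimethylsilyloxy)-4H-chromen-4-one | C[Si](C)(C)Oc1cc2occ(-c3ccc(O[Si](C)(C)C)c(CCC(C)(C)O[Si](C)(C)C)c3)c(=O)c2c(O[Si](C)(C)C)c1CC=C(C)C
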